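Ring A is disconnected last. Its contiguous C5-OH, C6-prenyl, C7-O, C8-H array, fused to ring C across C4a-C8a, is the 2-alkylresorcinol monosilyl ether that a Danheiser benzannulation delivers from a ketene and a siloxyalkyne. Irradiation of a 5-aryl-4-pyranon-2-yl diazomethyl ketone with a prenyl-substituted triisopropylsiloxyalkyne should trigger Wolff rearrangement, [2+2] addition, four-electron ring opening and six-electron closure in one flask. This builds the whole benzene ring with the prenyl group locked at C6 and the two ring A oxygens differentiated. The precursor is a kojic acid-derived pyranone already carrying ring B (joined by Suzuki coupling) and a C2 diazoacetyl group; fluoride then frees the three hydroxyls.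

Key step: step 12

Remark: Ar stands for 4-(triisopropylsilyloxy)-3-[3-methyl-3-(triethylsilyloxy)butyl]phenyl; purchased reagents appear under Conditions without a number; the target is achiral, and the two transient stereocentres (in 24 and 26) are racemic and vanish on aromatisation.

Step 1
Reactants: 1 dihydrocoumarin (chroman-2-one)
Product: 2 6-bromochroman-2-one
Conditions: Br2 (1.05 equiv), CH2Cl2, 0 °C to rt
Reagents that add atoms: bromine BrBr
Why: Electrophilic aromatic bromination is steered para to the ring oxygen, the strongest donor on the arene, so the 6-bromo lactone should predominate.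

Step 2
Reactants: 2 6-bromochroman-2-one
Product: 3 4-bromo-2-(3-hydroxy-3-methylbutyl)phenol
Conditions: MeMgBr (3.5 equiv), THF, 0 °C to rt; aq NH4Cl
Reagents that add atoms: methylmagnesium bromide C[Mg]Br
Why: Double Grignard addition to the lactone carbonyl opens the ring to the phenoxide and the tertiary alkoxide, the aryl bromide being inert to MeMgBr and the near-neutral quench avoiding acid-promoted closure to a 2,2-dimethylchroman.

Step 3
Reactants: 3 4-bromo-2-(3-hydroxy-3-methylbutyl)phenol
Product: 5 [4-bromo-2-(3-methyl-3-(triethylsilyloxy)butyl)phenoxy]triisopropylsilane (ArBr), via phenol TIPS ether 4 (not isolated)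
Conditions: TIPSOTf (1.05 equiv), 2,6-lutidine, CH2Cl2, −78 to 0 °C; then TESOTf (1.5 equiv), 0 °C
Reagents that add atoms: triisopropylsilyl triflate CC(C)[Si](C(C)C)(C(C)C)OS(=O)(=O)C(F)(F)F; triethylsilyl triflate CC[Si](CC)(CC)OS(=O)(=O)C(F)(F)F
Why: In this sequential silyl triflate silylation the bulky TIPSOTf should react at low temperature only with the phenol, after which the smaller TESOTf caps the hindered tertiary alcohol in the same flask, giving a base-stable aryl ether and a fluoride-labile tertiary ether.

Step 4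
Reactants: 5 ArBr
Product: 6 2-Ar-4,4,5,5-tetramethyl-1,3,2-dioxaborolane (ArBpin)
Conditions: B2pin2 (1.2 equiv), Pd(dppf)Cl2 (3 mol %), KOAc, 1,4-dioxane, 85 °C
Reagents that add atoms: bis(pinacolato)diboron CC1(C)OB(OC1(C)C)B1OC(C)(C)C(C)(C)O1
Why: Miyaura borylation of the unhindered aryl bromide uses only the weak base KOAc, which both silyl ethers tolerate.

Step 5
Reactants: 7 kojic acid
Product: 8 kojic acid 5-triflate (6-(hydroxymethyl)-4-oxo-4H-pyran-3-yl trifluoromethanesulfonate)
Conditions: PhNTf2 (1.05 equiv), Et3N (1.2 equiv), DMF, 0 °C to rt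
Reagents that add atoms: N-phenyl-bis(trifluoromethanesulfonimide) O=S(=O)(N(c1ccccc1)S(=O)(=O)C(F)(F)F)C(F)(F)F
Why: Chemoselective O-triflation: Et3N deprotonates only the acidic enolic 5-OH, and the mild triflyl donor PhNTf2 does not sulfonylate the neutral primary alcohol.

Step 6
Reactants: 6 ArBpin; 8 kojic acid 5-triflate
Product: 9 5-Ar-2-(hydroxymethyl)-4H-pyran-4-one
Conditions: Pd(dppf)Cl2 (5 mol %), K3PO4 (2 equiv), 1,4-dioxane/H2O (9:1), 60 °C
Reagents that add atoms: none
Why: Suzuki-Miyaura coupling of the electron-poor enol triflate should proceed at moderate temperature with a mild phosphate base that the 4-pyranone, the free primary alcohol and both silyl ethers tolerate.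

Step 7
Reactants: 9 5-Ar-2-(hydroxymethyl)-4H-pyran-4-one
Product: 10 5-Ar-4-oxo-4H-pyran-2-carboxylic acid
Conditions: TEMPO (10 mol %), NaClO2 (2 equiv), NaOCl (2 mol %), MeCN/pH 6.7 phosphate buffer, 35 °C; Na2SO3, then pH 4 work-up, used at once
Reagents that add atoms: sodium chlorite [Na+].[O-]Cl=O
Why: Oxoammonium-catalysed oxidation of the primary alcohol to the aldehyde, with chlorite oxidation of that aldehyde in the same pot, runs near neutral pH, so the silyl ethers, the pyranone and the silyloxyarene should survive.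

Step 8
Reactants: 11 trimethylsilylacetylene; 12 prenyl bromide
Product: 14 trimethyl(5-methylhex-4-en-1-yn-1-yl)silane, via bromomagnesium acetylide 13 (not isolated)
Conditions: EtMgBr (1.0 equiv), THF, 0 °C to rt; then CuBr·SMe2 (10 mol %), 12, rt to 45 °C
Reagents that add atoms: none
Why: Copper-catalysed allylic substitution by the alkynyl Grignard reagent should occur at the unhindered primary carbon of prenyl bromide, giving the skipped enyne with the trisubstituted alkene intact.

Step 9
Reactants: 14 trimethyl(5-methylhex-4-en-1-yn-1-yl)silane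
Product: 15 5-methylhex-4-en-1-yne
Conditions: K2CO3 (0.2 equiv), MeOH, 0 °C to rt, short; pentane extraction, kept as a titrated solution
Reagents that add atoms: none
Why: Carbonate-catalysed methanolysis of the alkynyl C-Si bond is mild enough, when cold and brief, to leave the skipped enyne unisomerised, and the volatile product is never concentrated to dryness.

Step 10
Reactants: 15 5-methylhex-4-en-1-yne
Product: 18 triisopropyl[(5-methylhex-4-en-1-yn-1-yl)oxy]silane, via lithium acetylide 16 (not isolated), via lithium ynolate 17 (not isolated)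
Conditions: n-BuLi (1.0 equiv), THF, −78 °C; LiOOt-Bu (from t-BuOOH, LiHMDS), −78 to 0 °C; TIPSOTf (1.5 equiv), −78 to 0 °C
Reagents that add atoms: tert-butyl hydroperoxide CC(C)(C)OO; triisopropylsilyl triflate CC(C)[Si](C(C)C)(C(C)C)OS(=O)(=O)C(F)(F)F
Why: Oxygen transfer from lithium tert-butyl peroxide to the lithium acetylide gives the ynolate, which the bulky silyl triflate traps on oxygen (acetylide oxidation followed by O-silylation), one equivalent of base touching only the terminal C-H.

Step 11
Reactants: 10 5-Ar-4-oxo-4H-pyran-2-carboxylic acid; 19 trimethylsilyldiazomethane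
Product: 22 2-(diazoacetyl)-5-Ar-4H-pyran-4-one, via mixed anhydride 20 (not isolated), via C-silyl diazoketone 21 (not isolated)
Conditions: i-BuOCOCl, N-methylmorpholine, THF, −15 °C; then 19 (1.5 equiv), MeCN, −15 to 4 °C; aq NaHCO3
Reagents that add atoms: none
Why: Acylation of the diazoalkane at the more electrophilic acyl carbonyl of the mixed carbonic anhydride (diazoketone synthesis of the Arndt-Eistert type) avoids HCl, low temperature and little excess reagent limit dipolar addition to the pyranone, and the C-silyl group is lost on the bicarbonate work-up.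

Step 12
Reactants: 22 2-(diazoacetyl)-5-Ar-4H-pyran-4-one; 18 triisopropyl[(5-methylhex-4-en-1-yn-1-yl)oxy]silane
Product: 27 3-Ar-5-hydroxy-6-prenyl-7-(triisopropylsilyloxy)-4H-chromen-4-one, via ketene 23 (not isolated), via cyclobutenone 24 (not isolated), via dienylketene 25 (not isolated), via keto tautomer 26 (not isolated)
Conditions: hν (LED, ca. 400 nm), 18 (1.5 equiv), degassed ClCH2CH2Cl, rt; then 80 °C
Reagents that add atoms: none
Why: Light near 400 nm expels N2 from 22 and the pyranonyl group shifts to the carbene carbon (Wolff rearrangement), so the former diazo carbon becomes C8 and the former carboxyl carbon becomes the ketene carbon and later C5; the nucleophilic, prenyl-bearing carbon of 18 then adds to that ketene carbon in a [2+2] cycloaddition (bonds C5-C6 and C7-C8) to give cyclobutenone 24, which on warming opens in a four-electron electrocyclic reaction (cleaving the temporary C5-C8 bond) to dienylketene 25. Ring A, the only ring kept, closes by a thermally allowed disrotatory six-electron electrocyclization of the ketene carbon onto pyranone C3 (bond C5-C4a), and enolization of dienone 26 gives the aromatic ring; the four-membered ring is made by the [2+2] addition and lost again. The closest known reaction is the diazoketone variant of the Danheiser benzannulation, practised with aryl, heteroaryl and alkenyl diazomethyl ketones and triisopropylsiloxyalkynes, here applied to a 4-pyranone whose C3 is the nucleophilic carbon of an enol ether in a ring with little aromatic stabilization to give up. No stereocenter remains, since those of 24 and 26 are transient and racemic and the geometry of 25 can equilibrate through reversible ring opening. Three selectivities are needed and the substrates set them: the polarity of the ynol ether places prenyl at C6 and silyloxy at C7, pyranone C2 has only C3 as a carbon neighbour so closure has a single site, and the electron-rich siloxyalkyne is a far better ketenophile than the trisubstituted prenyl alkene. The long wavelength excites the conjugated diazoketone but should spare the pyranone and the isoflavone chromophore, every hydroxyl is silylated so nothing intercepts the ketenes, and the new C5-OH is tied up by a hydrogen bond to the C4 carbonyl.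

Step 13
Reactants: 27 3-Ar-5-hydroxy-6-prenyl-7-(triisopropylsilyloxy)-4H-chromen-4-one
Product: 28 coloratanin A
Conditions: TBAF (4 equiv), AcOH (4 equiv), THF, 0 °C to rt; aq NH4Cl
Reagents that add atoms: none
Why: Fluoride-mediated desilylation should cleave the two aryl TIPS ethers and the tertiary TES ether, the acetic acid buffer keeping the medium neither strongly basic nor acidic so that neither side chain closes to a chroman and the tertiary alcohol is not dehydrated.

Compound list
1 | dihydrocoumarin (chroman-2-one) | O=C1CCc2ccccc2O1 | starting material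
2 | 6-bromochroman-2-one | O=C1CCc2cc(Br)ccc2O1 | intermediate
3 | 4-bromo-2-(3-hydroxy-3-methylbutyl)phenol | CC(C)(O)CCc1cc(Br)ccc1O | intermediate
4 | 4-[5-bromo-2-(triisopropylsilyloxy)phenyl]-2-methylbutan-2-ol (formed and consumed in step 3) | CC(C)(O)CCc1cc(Br)ccc1O[Si](C(C)C)(C(C)C)C(C)C | intermediate
5 | [4-bromo-2-(3-methyl-3-(triethylsilyloxy)butyl)phenoxy]triisopropylsilane (ArBr) | CC[Si](CC)(CC)OC(C)(C)CCc1cc(Br)ccc1O[Si](C(C)C)(C(C)C)C(C)C | intermediate
6 | 2-Ar-4,4,5,5-tetramethyl-1,3,2-dioxaborolane (ArBpin) | CC1(C)OB(c2ccc(O[Si](C(C)C)(C(C)C)C(C)C)c(CCC(C)(C)O[Si](CC)(CC)CC)c2)OC1(C)C | intermediate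
7 | kojic acid (5-hydroxy-2-(hydroxymethyl)-4H-pyran-4-one) | OCc1cc(=O)c(O)co1 | starting material
8 | kojic acid 5-triflate | OCc1cc(=O)c(OS(=O)(=O)C(F)(F)F)co1 | intermediate
9 | 5-Ar-2-(hydroxymethyl)-4H-pyran-4-one | OCc1cc(=O)c(-c2ccc(O[Si](C(C)C)(C(C)C)C(C)C)c(CCC(C)(C)O[Si](CC)(CC)CC)c2)co1 | intermediate
10 | 5-Ar-4-oxo-4H-pyran-2-carboxylic acid | OC(=O)c1cc(=O)c(-c2ccc(O[Si](C(C)C)(C(C)C)C(C)C)c(CCC(C)(C)O[Si](CC)(CC)CC)c2)co1 | intermediate
11 | trimethylsilylacetylene | C#C[Si](C)(C)C | starting material
12 | prenyl bromide (1-bromo-3-methylbut-2-ene) | CC(C)=CCBr | starting material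
13 | bromomagnesium (trimethylsilyl)acetylide (formed and consumed in step 8) | C[Si](C)(C)C#C[Mg]Br | intermediate
14 | trimethyl(5-methylhex-4-en-1-yn-1-yl)silane | CC(C)=CCC#C[Si](C)(C)C | intermediate
15 | 5-methylhex-4-en-1-yne | C#CCC=C(C)C | intermediate
16 | lithium 5-methylhex-4-en-1-yn-1-ide (formed and consumed in step 10) | [Li]C#CCC=C(C)C | intermediate
17 | lithium 5-methylhex-4-en-1-yn-1-olate, the ynolate (formed and consumed in step 10) | [Li]OC#CCC=C(C)C | intermediate
18 | triisopropyl[(5-methylhex-4-en-1-yn-1-yl)oxy]silane | CC(C)=CCC#CO[Si](C(C)C)(C(C)C)C(C)C | intermediate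
19 | trimethylsilyldiazomethane | C[Si](C)(C)C=[N+]=[N-] | starting material
20 | isobutyl carbonic 5-Ar-4-oxo-4H-pyran-2-carboxylic anhydride (formed and consumed in step 11) | CC(C)COC(=O)OC(=O)c1cc(=O)c(-c2ccc(O[Si](C(C)C)(C(C)C)C(C)C)c(CCC(C)(C)O[Si](CC)(CC)CC)c2)co1 | intermediate
21 | 2-diazo-2-(trimethylsilyl)-1-(5-Ar-4-oxo-4H-pyran-2-yl)ethanone (formed and consumed in step 11) | C[Si](C)(C)C(=[N+]=[N-])C(=O)c1cc(=O)c(-c2ccc(O[Si](C(C)C)(C(C)C)C(C)C)c(CCC(C)(C)O[Si](CC)(CC)CC)c2)co1 | intermediate
22 | 2-(diazoacetyl)-5-Ar-4H-pyran-4-one | [N-]=[N+]=CC(=O)c1cc(=O)c(-c2ccc(O[Si](C(C)C)(C(C)C)C(C)C)c(CCC(C)(C)O[Si](CC)(CC)CC)c2)co1 | intermediate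
23 | (5-Ar-4-oxo-4H-pyran-2-yl)ketene (formed and consumed in step 12) | O=C=Cc1cc(=O)c(-c2ccc(O[Si](C(C)C)(C(C)C)C(C)C)c(CCC(C)(C)O[Si](CC)(CC)CC)c2)co1 | intermediate
24 | 2-prenyl-3-(triisopropylsilyloxy)-4-(5-Ar-4-oxo-4H-pyran-2-yl)cyclobut-2-en-1-one, racemic (formed and consumed in step 12) | CC(C)=CCC1=C(O[Si](C(C)C)(C(C)C)C(C)C)C(c2cc(=O)c(-c3ccc(O[Si](C(C)C)(C(C)C)C(C)C)c(CCC(C)(C)O[Si](CC)(CC)CC)c3)co2)C1=O | intermediate
25 | 2-prenyl-3-(triisopropylsilyloxy)-4-(5-Ar-4-oxo-4H-pyran-2-yl)buta-1,3-dien-1-one, pyranonyl group cis to the ketene-bearing carbon (formed and consumed in step 12) | O=C=C(CC=C(C)C)/C(O[Si](C(C)C)(C(C)C)C(C)C)=C\c1cc(=O)c(-c2ccc(O[Si](C(C)C)(C(C)C)C(C)C)c(CCC(C)(C)O[Si](CC)(CC)CC)c2)co1 | intermediate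
26 | 3-Ar-6-prenyl-7-(triisopropylsilyloxy)-4aH-chromene-4,5-dione, the 4a-H keto tautomer, racemic (formed and consumed in step 12) | CC(C)=CCC1=C(O[Si](C(C)C)(C(C)C)C(C)C)C=C2OC=C(c3ccc(O[Si](C(C)C)(C(C)C)C(C)C)c(CCC(C)(C)O[Si](CC)(CC)CC)c3)C(=O)C2C1=O | intermediate
27 | 3-Ar-5-hydroxy-6-prenyl-7-(triisopropylsilyloxy)-4H-chromen-4-one (tris-silylated coloratanin A) | CC(C)=CCc1c(O[Si](C(C)C)(C(C)C)C(C)C)cc2occ(-c3ccc(O[Si](C(C)C)(C(C)C)C(C)C)c(CCC(C)(C)O[Si](CC)(CC)CC)c3)c(=O)c2c1O | intermediate
28 | coloratanin A | CC(C)=CCc1c(O)cc2occ(-c3ccc(O)c(CCC(C)(C)O)c3)c(=O)c2c1O | target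

Total step count: 13. Longest linear sequence: 9 steps (1, 2, 3, 4, 6, 7, 11, 12, 13) from dihydrocoumarin.

Steps most likely to fail

Step 12. What may go wrong: photoreactions of the 4-pyranone or of the isoflavone product compete with the Wolff rearrangement, the ketene dimerises before it meets the alkyne, or light absorption by the product stalls conversion. Fallback: the same ketene is released in the dark by dehydrochlorination instead of photolysis. It sets out from diazoketone 22. Wolff rearrangement catalysed by silver benzoate (PhCO2Ag) with Et3N in aqueous THF, shielded from light, should give the homologous (5-Ar-4-oxo-4H-pyran-2-yl)acetic acid F1, kept cold because it can decarboxylate. 1-Chloro-N,N,2-trimethylprop-1-en-1-amine in CH2Cl2 should convert it under neutral conditions into (5-Ar-4-oxo-4H-pyran-2-yl)acetyl chloride F2. Slow addition of Et3N to F2 and siloxyalkyne 18 in toluene at room temperature should generate ketene 23, where the fallback rejoins the route; heating then carries 24 through 25 and 26 to 27.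

Step 11. What may go wrong: the diazoalkane adds as a 1,3-dipole across the electron-poor C2=C3 bond of the acylpyranone, attacks the carbonate carbonyl of the mixed anhydride, or acylates too slowly at its hindered silylated carbon. Fallback: the diazo group is installed by deacylative diazo transfer to a methyl ketone instead of by acylating a diazoalkane. It sets out from alcohol 9. MnO2 in CH2Cl2 should give 5-Ar-4-oxo-4H-pyran-2-carbaldehyde F3. MeMgBr at −78 °C, where the aldehyde reacts far faster than the vinylogous ester carbonyl, should give racemic 5-Ar-2-(1-hydroxyethyl)-4H-pyran-4-one F4. Dess-Martin periodinane should give 2-acetyl-5-Ar-4H-pyran-4-one F5. LiHMDS and 2,2,2-trifluoroethyl trifluoroacetate at −78 °C should give 4,4,4-trifluoro-1-(5-Ar-4-oxo-4H-pyran-2-yl)butane-1,3-dione F6. Methanesulfonyl azide, Et3N and water in MeCN should then transfer the diazo group with loss of the trifluoroacetyl group, returning to the route at diazoketone 22.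

Step 10. What may go wrong: the base isomerises the skipped enyne through its doubly activated CH2 group, oxygen transfer to the acetylide stays incomplete, or the ynolate is silylated on carbon to a silylketene. Fallback: the same ynolate is reached by reductive fragmentation of an α,α-dibromo ester, with no 1,4-enyne on the way. It sets out from prenyl bromide 12. Alkylation of the lithium enolate of ethyl acetate (LDA, THF, −78 °C) should give ethyl 5-methylhex-4-enoate F7. Two rounds of enolate bromination (LiHMDS, BrCF2CF2Br, −78 °C) should give racemic ethyl 2-bromo-5-methylhex-4-enoate F8 and then ethyl 2,2-dibromo-5-methylhex-4-enoate F9. tert-Butyllithium (4 equiv, THF, −78 to 0 °C) should effect double lithium-halogen exchange and loss of ethoxide to give lithium ynolate 17, where the fallback rejoins the route; O-silylation with TIPSOTf then gives 18.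

Further compounds
F1 | step 12 | (5-Ar-4-oxo-4H-pyran-2-yl)acetic acid | OC(=O)Cc1cc(=O)c(-c2ccc(O[Si](C(C)C)(C(C)C)C(C)C)c(CCC(C)(C)O[Si](CC)(CC)CC)c2)co1
F2 | step 12 | (5-Ar-4-oxo-4H-pyran-2-yl)acetyl chloride | ClC(=O)Cc1cc(=O)c(-c2ccc(O[Si](C(C)C)(C(C)C)C(C)C)c(CCC(C)(C)O[Si](CC)(CC)CC)c2)co1
F3 | step 11 | 5-Ar-4-oxo-4H-pyran-2-carbaldehyde | O=Cc1cc(=O)c(-c2ccc(O[Si](C(C)C)(C(C)C)C(C)C)c(CCC(C)(C)O[Si](CC)(CC)CC)c2)co1
F4 | step 11 | 5-Ar-2-(1-hydroxyethyl)-4H-pyran-4-one (racemic) | CC(O)c1cc(=O)c(-c2ccc(O[Si](C(C)C)(C(C)C)C(C)C)c(CCC(C)(C)O[Si](CC)(CC)CC)c2)co1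
F5 | step 11 | 2-acetyl-5-Ar-4H-pyran-4-one | CC(=O)c1cc(=O)c(-c2ccc(O[Si](C(C)C)(C(C)C)C(C)C)c(CCC(C)(C)O[Si](CC)(CC)CC)c2)co1
F6 | step 11 | 4,4,4-trifluoro-1-(5-Ar-4-oxo-4H-pyran-2-yl)butane-1,3-dione | O=C(CC(=O)c1cc(=O)c(-c2ccc(O[Si](C(C)C)(C(C)C)C(C)C)c(CCC(C)(C)O[Si](CC)(CC)CC)c2)co1)C(F)(F)F
F7 | step 10 | ethyl 5-methylhex-4-enoate | CCOC(=O)CCC=C(C)C
F8 | step 10 | ethyl 2-bromo-5-methylhex-4-enoate (racemic) | CCOC(=O)C(Br)CC=C(C)C
F9 | step 10 | ethyl 2,2-dibromo-5-methylhex-4-enoate | CCOC(=O)C(Br)(Br)CC=C(C)C
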